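**Plan**

1. Retrosynthesis: the C4 methylene of the target is traced back to a C4–SPh group. The pyran ring is then cut at C2–C3 and C4–C4a, separating a two-carbon alkene (C3–C4, phenyl vinyl sulfide) from an O-aryl oxocarbenium ion (C4a–C8a–O1–C2). The cation is traced through its O1–C2 bond to an acetal of 3,4,5-trimethoxybenzaldehyde with 2,3-dimethoxyphenol.
2. Enabling feature: O1 sits on C8a of ring A, whose only unsubstituted ortho carbon is C4a (C8 carries OMe), and C4a lies para to the C7 methoxy group. C2 bears the cation-stabilising trimethoxyphenyl ring, so ring A–O1–C2 can act as a cationic 2-oxadiene with a single closure site.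
3. Forward: aldehyde → benzal chloride → symmetric bis(2,3-dimethoxyphenyl) acetal; one cationic (4+2) annulation with phenyl vinyl sulfide then builds the pyran ring (the only ring made), and nickel boride removes the sulfur.
4. A symmetric diaryl acetal is chosen over an aryl methyl acetal because it can ionise in one direction only. An aryl methyl acetal can also expel the phenol to give the more stable O-methyl cation, which would divert the vinyl sulfide.
5. Stereochemistry: C2 (S) is set in the annulation by the chiral counter-anion of a Brønsted acid catalyst. The C4 centre formed in the same step is erased by the desulfurisation, which does not touch C2.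

Key step: step 3

Assumption: the sense of induction of the chiral acid in step 3 cannot be predicted with confidence; a first run is to show which catalyst enantiomer is the one delivering (2S).

**Route**

Step 1
Reactants: 1 3,4,5-trimethoxybenzaldehyde
Product: 2 5-(dichloromethyl)-1,2,3-trimethoxybenzene
Conditions: SOCl2 (2 equiv), DMF (cat.), CH2Cl2, 40 °C; evaporate, use crude under argon
Reagents that add atoms: thionyl chloride, O=S(Cl)Cl
Why: Deoxygenative gem-dichlorination of an aromatic aldehyde through the Vilsmeier-type chloroiminium species from SOCl2 and DMF is a standard route to benzal chlorides; the methyl ethers are inert to it and no stereocenter is involved.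

Step 2
Reactants: 2 5-(dichloromethyl)-1,2,3-trimethoxybenzene; 3 2,3-dimethoxyphenol (2.2 equiv)
Product: 6 5-[bis(2,3-dimethoxyphenoxy)methyl]-1,2,3-trimethoxybenzene, via sodium 2,3-dimethoxyphenoxide 4 (not isolated), via chloro aryl ether 5 (not isolated)
Conditions: NaH (2.1 equiv), THF, 0 °C; then 2, DMF, 0 °C to rt
Reagents that add atoms: none
Why: This is a twofold Williamson-type etherification in which the benzylic gem-dichloride ionises easily (first to an aryl-stabilised, then to an aryloxy-stabilised cation) and the phenoxide attacks through oxygen in the dipolar aprotic medium, while the basic conditions exclude the acid-mediated Friedel–Crafts C-alkylation an electron-rich phenol would otherwise suffer; the acetal carbon of 6 carries two identical aryloxy groups and is not a stereocenter.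

Step 3
Reactants: 6 5-[bis(2,3-dimethoxyphenoxy)methyl]-1,2,3-trimethoxybenzene; 7 phenyl vinyl sulfide (2 equiv)
Product: 10 (2S,4S)-7,8-dimethoxy-4-(phenylsulfanyl)-2-(3,4,5-trimethoxyphenyl)chromane, via O-aryl oxocarbenium ion 8 (not isolated), via thionium ion 9 (not isolated)
Conditions: 3,3'-bis(2,4,6-triisopropylphenyl)-1,1'-binaphthyl-2,2'-diyl N-triflylphosphoramide (10 mol %, as whichever enantiomer delivers (2S)-10), 4 Å MS, toluene/CH2Cl2, −60 °C; Et3N quench
Reagents that add atoms: none
Why: Proposed new method: The chiral N-triflylphosphoramide protonates an aryloxy oxygen of 6 and expels 2,3-dimethoxyphenol, the only ionisation open to the symmetric acetal, to give the O-aryl oxocarbenium ion 8 as a contact ion pair with the chiral anion; the CH2 terminus of 7 adds to C2 (C2–C3 bond), and the resulting thionium ion 9 is attacked at C4 by C4a of ring A (C4–C4a bond), after which loss of the arenium proton returns the acid. The closest known reaction types are the racemic Lewis acid promoted oxa-Povarov annulation of O-aryl oxocarbenium ions with alkenes, the chiral phosphoric acid catalysed Povarov reaction of N-aryl imines and chiral-anion-controlled additions to cyclic oxocarbenium ions; what is new is enantiocontrol of an acyclic O-aryl oxocarbenium ion in this stepwise (4+2) process. The pyran ring closes by a 6-exo-trig Friedel–Crafts attack of the arene on the thionium carbon. C2 (S) is fixed in the intermolecular C2–C3 bond formation by the chiral anion, which shields one face of the planar cation (catalyst control, since 6 is achiral), whereas C4 arises under substrate control through a chair-like closure that should place the aryl and phenylsulfanyl groups equatorial (2,4-cis); its configuration is of no consequence because C4 is reduced in step 4. The step needs site selectivity in the ring closure, which is secured because C4a is the only unsubstituted carbon ortho to O1 and is activated by the para methoxy group at C7, and it needs chemoselectivity of 7 for carbon–carbon bond formation over acid-initiated oligomerisation, which the low temperature and the catalytic amount of acid should favour. Enantiopurity additionally requires that no achiral acid is present and that the mixture is quenched with Et3N while cold, so that the benzylic C2–O1 bond of 10 is not reopened.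

Step 4
Reactants: 10 (2S,4S)-7,8-dimethoxy-4-(phenylsulfanyl)-2-(3,4,5-trimethoxyphenyl)chromane
Product: 11 (2S)-7,8-dimethoxy-2-(3,4,5-trimethoxyphenyl)chromane, that is (2S)-7,8,3',4',5'-pentamethoxyflavan
Conditions: NiCl2·6H2O, NaBH4 (excess), MeOH/THF, 0 °C to rt
Reagents that add atoms: none
Why: Reductive desulfurisation with nickel boride (Ni2B, formed in the flask from NiCl2 and NaBH4) hydrogenolyses the benzylic C4–S bond and the S–phenyl bond while leaving the aryl methyl ethers and the C2–O1 ether untouched, so C4 becomes a methylene group and the C2 centre set in step 3 is carried into the target unchanged.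

**Compound list**

1 | 3,4,5-trimethoxybenzaldehyde | O=Cc1cc(OC)c(OC)c(OC)c1 | starting material
2 | 5-(dichloromethyl)-1,2,3-trimethoxybenzene | ClC(Cl)c1cc(OC)c(OC)c(OC)c1 | intermediate
3 | 2,3-dimethoxyphenol | Oc1cccc(OC)c1OC | starting material
4 | sodium 2,3-dimethoxyphenoxide | [Na+].[O-]c1cccc(OC)c1OC | intermediate
5 | 1-[chloro(3,4,5-trimethoxyphenyl)methoxy]-2,3-dimethoxybenzene (racemic) | COc1cc(C(Cl)Oc2cccc(OC)c2OC)cc(OC)c1OC | intermediate
6 | 5-[bis(2,3-dimethoxyphenoxy)methyl]-1,2,3-trimethoxybenzene (achiral) | COc1cc(C(Oc2cccc(OC)c2OC)Oc2cccc(OC)c2OC)cc(OC)c1OC | intermediate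
7 | phenyl vinyl sulfide | C=CSc1ccccc1 | starting material
8 | (2,3-dimethoxyphenyl)[(3,4,5-trimethoxyphenyl)methylidene]oxonium, cation drawn, counter-ion is the chiral phosphoramide anion | COc1cc(C=[O+]c2cccc(OC)c2OC)cc(OC)c1OC | intermediate
9 | [(3S)-3-(2,3-dimethoxyphenoxy)-3-(3,4,5-trimethoxyphenyl)propylidene](phenyl)sulfonium, cation drawn, same counter-ion | COc1cc([C@H](CC=[S+]c2ccccc2)Oc2cccc(OC)c2OC)cc(OC)c1OC | intermediate
10 | (2S,4S)-7,8-dimethoxy-4-(phenylsulfanyl)-2-(3,4,5-trimethoxyphenyl)chromane (2,4-cis) | COc1cc([C@@H]2C[C@H](Sc4ccccc4)c3ccc(OC)c(OC)c3O2)cc(OC)c1OC | intermediate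
11 | (2S)-7,8-dimethoxy-2-(3,4,5-trimethoxyphenyl)chromane, (2S)-7,8,3',4',5'-pentamethoxyflavan | COc1cc([C@@H]2CCc3ccc(OC)c(OC)c3O2)cc(OC)c1OC | target

**Step count**

Total steps: 4. Longest linear sequence: 4 steps (1 → 2 → 6 → 10 → 11).

**Steps most likely to fail**

Step 3 (proposed new method). The ion pair may discriminate the two faces of the cation poorly, because the O-aryl oxocarbenium ion offers no hydrogen-bond anchor to the anion. A racemic background pathway, acid-initiated oligomerisation of the vinyl sulfide, or intermolecular arylation by the liberated phenol may also compete with the annulation. The fallback uses known chemistry and a different logic: C2 is set by catalytic asymmetric ketone reduction and the O1–C2 bond is closed with inversion. It sets out from 3 and returns to the route at 11, bypassing 6 and 10. Magnesium-mediated ortho-formylation of 3 (MgCl2, Et3N, paraformaldehyde, MeCN, reflux) at its only free ortho position should give 2-hydroxy-3,4-dimethoxybenzaldehyde F1. Claisen–Schmidt condensation of this with purchased 1-(3,4,5-trimethoxyphenyl)ethan-1-one F2 (KOH, EtOH) should give (E)-3-(2-hydroxy-3,4-dimethoxyphenyl)-1-(3,4,5-trimethoxyphenyl)prop-2-en-1-one F3. Hydrogenation of the alkene (H2, Pd/C, EtOAc) should give 3-(2-hydroxy-3,4-dimethoxyphenyl)-1-(3,4,5-trimethoxyphenyl)propan-1-one F4. Noyori asymmetric transfer hydrogenation with RuCl[(R,R)-TsDPEN](p-cymene) in HCO2H/Et3N is expected to give 6-[(3R)-3-hydroxy-3-(3,4,5-trimethoxyphenyl)propyl]-2,3-dimethoxyphenol F5. An intramolecular Mitsunobu reaction (PPh3, DIAD, THF, 0 °C) should then displace the benzylic hydroxyl by the phenol oxygen with inversion and give 11.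

Step 2. Adventitious water may hydrolyse the dichloride back to the aldehyde, the second substitution may stall, or the ambident phenoxide may alkylate at carbon. The fallback replaces substitution by acetal exchange; it sets out from 1 and returns at 6, bypassing 2. Treatment of 1 with trimethyl orthoformate (cat. TsOH, MeOH) should give 5-(dimethoxymethyl)-1,2,3-trimethoxybenzene F6. Exchange of both methoxy groups with 3 (2.5 equiv, cat. pyridinium p-toluenesulfonate, toluene, methanol removed under reduced pressure over 5 Å MS) should then lead to 6. The weak acid is chosen to limit Friedel–Crafts C-alkylation of the phenol.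

Step 4. The nickel surface may hydrogenolyse the benzylic C2–O1 ether bond, or the carbon–sulfur cleavage may stall. The fallback changes the mode of cleavage from surface hydrogenolysis to single-electron reduction of a sulfone; it sets out from 10 and returns at 11. Oxidation of 10 (mCPBA, 2.2 equiv, NaHCO3, CH2Cl2, 0 °C) should give (2S,4S)-7,8-dimethoxy-4-(phenylsulfonyl)-2-(3,4,5-trimethoxyphenyl)chromane F7. Reductive desulfonylation with Mg in MeOH should then give 11 without involving C2.

**Further compounds**

F1 | step 3 | 2-hydroxy-3,4-dimethoxybenzaldehyde | O=Cc1ccc(OC)c(OC)c1O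
F2 | step 3 | 1-(3,4,5-trimethoxyphenyl)ethan-1-one (purchased) | CC(=O)c1cc(OC)c(OC)c(OC)c1
F3 | step 3 | (E)-3-(2-hydroxy-3,4-dimethoxyphenyl)-1-(3,4,5-trimethoxyphenyl)prop-2-en-1-one | COc1cc(C(=O)/C=C/c2ccc(OC)c(OC)c2O)cc(OC)c1OC
F4 | step 3 | 3-(2-hydroxy-3,4-dimethoxyphenyl)-1-(3,4,5-trimethoxyphenyl)propan-1-one | COc1cc(C(=O)CCc2ccc(OC)c(OC)c2O)cc(OC)c1OC
F5 | step 3 | 6-[(3R)-3-hydroxy-3-(3,4,5-trimethoxyphenyl)propyl]-2,3-dimethoxyphenol | COc1cc([C@H](O)CCc2ccc(OC)c(OC)c2O)cc(OC)c1OC
F6 | step 2 | 5-(dimethoxymethyl)-1,2,3-trimethoxybenzene | COC(OC)c1cc(OC)c(OC)c(OC)c1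
F7 | step 4 | (2S,4S)-7,8-dimethoxy-4-(phenylsulfonyl)-2-(3,4,5-trimethoxyphenyl)chromane | COc1cc([C@@H]2C[C@H](S(=O)(=O)c4ccccc4)c3ccc(OC)c(OC)c3O2)cc(OC)c1OC
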